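Time comes first: this flask runs to 30 h, and the grey run reads target 26% at 2.50 h and 26% at 30.0 h, so the end state has to be reckoned.

common to all: starting material 0.50 M

| run | first nucleophile | second nucleophile | remark | time |
|---|---|---|---|---|
| grey | 0.65 equiv | 0.50 equiv | run made earlier |  |
| ochre | 2.6 equiv | 0.50 equiv | run made earlier |  |
| violet | 1.3 equiv | 0.25 equiv | run made earlier |  |
| flask | 1.30 equiv | 0.500 equiv |  | 30 h |

| run | time / h | other capture product / % | target / % |
|---|---|---|---|
| grey | 2.50 | 51 | 26 |
| grey | 4.00 | 52 | 23 |
| grey | 6.00 | 49 | 23 |
| grey | 10.0 | 53 | 23 |
| grey | 20.0 | 52 | 27 |
| grey | 30.0 | 51 | 26 |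
| ochre | 5.00 | 51 | 48 |
| ochre | 10.0 | 49 | 44 |
| ochre | 15.0 | 50 | 43 |
| ochre | 20.0 | 48 | 45 |
| ochre | 25.0 | 50 | 45 |
| ochre | 30.0 | 49 | 45 |
| violet | 2.50 | 26 | 58 |
| violet | 5.00 | 25 | 60 |
| violet | 8.00 | 24 | 60 |
| violet | 15.0 | 27 | 62 |
| violet | 30.0 | 25 | 61 |

(scatter of a reading: 1.5 percentage points)

- the analysis behind the earlier runs scatters by 1.5 percentage points, standard deviation
- a reading or a percentage of target counts all its forms, free or not

* share of other capture product in other capture product plus target at 4.0 min
* share of other capture product in other capture product plus target at 80 min
* share of other capture product in other capture product plus target at 30 h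
* which of other capture product and target there is more of at 30 h

The second setting is the second nucleophile. By hand, each part charged should end as other capture product, and the readings show this: 51% from 0.50 equiv in the grey run, 25% from 0.25 equiv in the violet run. It is the limiting reagent of the capture.

The third setting is the first nucleophile. By hand, target should fill the room that capture leaves, 50.0% in the ochre run. Yet the ochre run, with 2.6 equiv charged, averages 45.0% of target, the grey run 24.7% and the violet run 60.2%. One combination stays steady across these runs: grey gives 0.102, ochre 0.107 and violet 0.103, with a mean of 0.104. This reading is the leftover product: the fraction of starting material in neither product, times the free first nucleophile as a fraction of the starting material charged.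

For the flask, the reckoning here sets other capture product at 0.500 equiv and seeks the target that restores this product, which gives 38.6% and a share of 56.4% at 30 h. It says nothing about 4.0 min, since no reading stands before 2.50 h.

The forecast gives shares of 55%, 56% and 56%, with other capture product ahead, and remarks that “nothing shows the early kinetics”.

The flask gives 45.9%, 55.7% and 56.5%, with other capture product ahead at 50.0% against 38.6% of target, crystals counted in; the leftover product 0.104 had given 38.6%.

    starting material → intermediate (k = 0.0740 /min)
    crystals ⇌ target, rate k2*(cs2 - [target]) while solid is left; crystals form when [target] > cs2 (solubility = 23.0 mM, k = 0.780 /min)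
    second nucleophile + intermediate → other capture product (k = 0.820 /M/min)
    first nucleophile + intermediate ⇌ target (K = 0.880 /M, k = 1.80 /M/min)

The forecast and the flask part at 4.0 min, 55% against 45.9%, and the flask's two products stand level at 5.94 min. The neighbouring flask charges 0.200 equiv of second nucleophile. The same reckoning with 0.104 gives it 64.2% of target and a share of 23.8%. At 30.0 h that neighbouring flask holds 20.0% of other capture product, a share of 23.8%, and, crystals counted in, 64.1% of target.

The data were generated by integration for an exercise, noise included.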